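Everything hangs on cutting the C3–C4 bond of ring A. (R)-Carvone supplies ring B complete (C5 to C10, the C8 methyl group, C7=C8), and its isopropenyl group already holds C4. The key step exploits the fact that in ring A this quaternary, doubly methylated C4 sits next to the oxygen-bearing C3. The precursor is carvone carrying at C10 a methyl group and, on the face opposite the isopropenyl group, a 3-oxopropyl chain. Hydrogen-atom transfer to the isopropenyl CH2 creates the second C4 methyl group and a tertiary radical that closes onto the aldehyde. One operation therefore gives ring A, the quaternary carbon and the 3β-alcohol. The C11–C16 chain enters afterwards at the C9 ketone.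

Key step: step 4

Remark: labdane numbering (C1–C20) is used for all carvone-derived compounds, including the monocyclic ones. The target is (3S,5R,9S,10R,13S), that is 3β-O, 5α-H, 9α-H, 10β-CH3. Compound 4 is carried on as a mixture of C10 epimers because step 2 flattens this centre.

Step 1
Reactants: 1 (R)-carvone; 2 iodomethane
Product: 4 6-methylcarvone [(5R)-2,6-dimethyl-5-(prop-1-en-2-yl)cyclohex-2-en-1-one; epimers at the new methine C10], via lithium dienolate 3 (not isolated)
Conditions: LiN(iPr)2, THF, −78 °C; MeI, −78 to 0 °C
Reagents that add atoms: iodomethane (2), CI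
Why: Kinetic α′-deprotonation of the enone at the C10 methylene gives the cross-conjugated lithium dienolate, and its SN2 methylation (enolate alkylation) is routine for carvone; C5 is untouched and the epimer mixture at C10 does not matter because the next step turns this carbon into an enolate again.

Step 2
Reactants: 4 6-methylcarvone; 5 propargyl bromide (3-bromoprop-1-yne)
Product: 7 (5S,6S)-2,6-dimethyl-5-(prop-1-en-2-yl)-6-(prop-2-yn-1-yl)cyclohex-2-en-1-one (propargyl trans to isopropenyl), via lithium enolate 6 (not isolated)
Conditions: LiN(iPr)2, THF, −78 °C; HC≡CCH2Br, −78 °C to rt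
Reagents that add atoms: propargyl bromide (5), C#CCBr
Why: Second enolate alkylation, run with an activated propargylic bromide because a tetrasubstituted enolate reacts sluggishly with unactivated halides; the C5 isopropenyl group turns pseudoaxial to avoid allylic strain with the C10 methyl group and shields its own face, so the electrophile enters anti to it and sets the quaternary C10 with the three-carbon chain trans to the isopropenyl group (later 10β-methyl, trans ring fusion).

Step 3
Reactants: 7 propargyl ketone
Product: 9 6-methyl-6-(3-oxopropyl)carvone = 3-[(1S,6S)-1,3-dimethyl-2-oxo-6-(prop-1-en-2-yl)cyclohex-3-en-1-yl]propanal, via alkenylborane 8 (not isolated)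
Conditions: (c-C6H11)2BH (from BH3·SMe2 + cyclohexene), THF, 0 °C; H2O2, pH 7 phosphate buffer, 0 °C to rt
Reagents that add atoms: hydrogen peroxide, OO
Why: Anti-Markovnikov hydroboration–oxidation of a terminal alkyne: the bulky dialkylborane adds to the alkyne much faster than to the hindered 1,1-disubstituted alkene or the flanked conjugated ketone, places boron on the terminal carbon (C3), and buffered peroxide converts the alkenylborane through the enol into the aldehyde without the hydroperoxide anion needed for enone epoxidation; no stereocentre is made or touched.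

Step 4
Reactants: 9 6-methyl-6-(3-oxopropyl)carvone
Product: 10 3β-hydroxy-4,4,8,10-tetramethyl-trans-octal-7-en-9-one (5α-H; 10β-CH3) = (4aS,6S,8aS)-6-hydroxy-2,5,5,8a-tetramethyl-4a,5,6,7,8,8a-hexahydronaphthalen-1(4H)-one
Conditions: Fe(acac)3 (0.3 equiv), PhSiH3 (2.5 equiv), EtOH (0.02 M), Ar, 60 °C
Reagents that add atoms: none
Why: Fe(acac)3 and PhSiH3 in ethanol form an iron hydride that passes a hydrogen atom to the unsubstituted CH2 end of the isopropenyl group, which becomes the second methyl group on C4 and leaves a nucleophilic tertiary radical at C4; this radical adds to the aldehyde carbon C3, and the resulting alkoxy radical is reduced by divalent iron and protonated by ethanol, which regenerates trivalent iron for the next cycle. The closest known reaction type is the metal-hydride hydrogen-atom-transfer (Mukaiyama-type) reductive cyclisation of unactivated alkenes onto tethered ketones and aldehydes. Ring A (C4, C5, C10, C1, C2, C3) closes in the 6-exo-trig mode, with the carbonyl oxygen outside the new ring. C3 is the only new stereocentre and is controlled by a chair-like transition state built on the fixed trans C5/C10 pair, in which the C=O oxygen lies equatorial and so avoids the syn-axial H1α and H5α, giving the 3β-alcohol; reversibility of the addition works in the same direction. The step needs chemoselective hydrogen-atom transfer to the electron-rich 1,1-disubstituted alkene in the presence of the electron-poor, trisubstituted C7=C8 enone, which is a much slower hydrogen-atom acceptor, and the C4 radical could reach C7, C8 or C9 only through strained four- or five-membered bridged rings, while high dilution holds back intermolecular Giese addition to the enone.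

Step 5
Reactants: 10 hydroxy enone
Product: 11 3β-(tert-butyldimethylsilyloxy)-4,4,8,10-tetramethyl-trans-octal-7-en-9-one
Conditions: TBSOTf, 2,6-lutidine, CH2Cl2, 0 °C
Reagents that add atoms: tert-butyldimethylsilyl triflate, CC(C)(C)[Si](C)(C)OS(=O)(=O)C(F)(F)F
Why: Standard silyl ether formation; the reactive silyl triflate overcomes the neopentyl-type hindrance of the equatorial 3β-alcohol next to C4, and the weak, hindered base leaves the enone alone.

Step 6
Reactants: 12 (S)-citronellol
Product: 13 (S)-citronellyl tert-butyldimethylsilyl ether
Conditions: TBSCl, imidazole, CH2Cl2, rt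
Reagents that add atoms: tert-butyldimethylsilyl chloride, CC(C)(C)[Si](C)(C)Cl
Why: Standard imidazole-promoted silylation of a primary alcohol; the future C13 (citronellol C3) is remote and unaffected.

Step 7
Reactants: 13 silyl ether
Product: 15 (S)-6-(tert-butyldimethylsilyloxy)-4-methylhexanoic acid, via aldehyde 14 (not isolated)
Conditions: RuCl3·3H2O (2 mol %), NaIO4 (4 equiv), EtOAc/MeCN/H2O, rt
Reagents that add atoms: sodium periodate, [Na+].[O-]I(=O)(=O)=O
Why: Catalytic RuO4 oxidative cleavage (Sharpless conditions) cuts the electron-rich trisubstituted alkene to acetone plus the aldehyde, which is oxidised on to the acid in the same flask; the stereocentre is γ to the new carboxyl group and cannot epimerise.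

Step 8
Reactants: 15 acid
Product: 17 (R)-tert-butyl[(5-iodo-3-methylpentyl)oxy]dimethylsilane, via acyl hypoiodite 16 (not isolated)
Conditions: PhI(OAc)2, I2, cyclohexane, hν (W lamp), reflux
Reagents that add atoms: iodine, II
Why: Suárez modification of the Hunsdiecker reaction: the acyl hypoiodite homolyses under light, loses CO2, and iodine captures the primary radical at close to the diffusion limit, which removes the one surplus carbon of the cleaved citronellol chain so that the fragment is exactly C11–C16; the C13 centre is not involved (its descriptor becomes R only through the priority of iodine).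

Step 9
Reactants: 17 iodide; 11 silyloxy enone
Product: 19 (13S)-3β,15-bis(tert-butyldimethylsilyloxy)labd-7-en-9-ol (9β-OH expected), via alkyllithium 18 (not isolated)
Conditions: 17 (1.5 equiv), t-BuLi (3.0 equiv), Et2O/pentane, −78 °C; then 11, −78 to 0 °C; H2O
Reagents that add atoms: none
Why: Lithium–iodine exchange followed by 1,2-addition of a hard primary alkyllithium to a ketone that has no α-hydrogen (C10 quaternary, C8 sp2) forms C9–C11; approach anti to the axial 10β-methyl group should give mainly the 9β-alcohol, but this centre is erased in step 10 so its configuration is irrelevant.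

Step 10
Reactants: 19 tertiary allylic alcohol
Product: 20 (13S)-3β,15-bis(tert-butyldimethylsilyloxy)labd-8-en-7-one
Conditions: [C5H5NH][CrO3Cl] (3 equiv), 4 Å MS, CH2Cl2, rt
Reagents that add atoms: pyridinium chlorochromate, [O-][Cr](=O)(=O)Cl.c1cc[nH+]cc1 (the C7 oxygen is a chromate oxygen)
Why: Babler–Dauben oxidative transposition: the tertiary allylic chromate ester undergoes a [3,3] shift to the less hindered C7 and is oxidised there, which moves the oxygen from C9 to C7 and leaves the side chain on the β-carbon of a new C8=C9 enone; silyl ethers tolerate the reagent.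

Step 11
Reactants: 20 transposed enone
Product: 22 (13S)-3β,15-bis(tert-butyldimethylsilyloxy)labd-7-en-7-yl triflate (9α-H), via lithium enolate 21 (not isolated)
Conditions: Li (2.2 equiv), t-BuOH (1 equiv), NH3/THF, −78 °C; evaporate NH3; PhNTf2, THF, 0 °C to rt
Reagents that add atoms: N-phenylbis(trifluoromethanesulfonimide), O=S(=O)(N(c1ccccc1)S(=O)(=O)C(F)(F)F)C(F)(F)F
Why: Dissolving-metal enone reduction with regiospecific enolate trapping as the enol triflate: two electrons and one proton give the C7–C8 lithium enolate, the C9 carbanion being protonated along the axial α trajectory that keeps overlap with the enolate π system and lies away from the 10β-methyl group, which sets 9α-H with the side chain equatorial, and O-sulfonylation then locks the double bond at C7=C8.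

Step 12
Reactants: 22 enol triflate
Product: 23 (13S)-3β,15-bis(tert-butyldimethylsilyloxy)labd-7-ene
Conditions: Pd(OAc)2 (5 mol %), PPh3 (10 mol %), HCO2H (2 equiv), Et3N (3 equiv), DMF, 60 °C
Reagents that add atoms: none
Why: Palladium-catalysed formate hydrogenolysis of an enol triflate (oxidative addition to zerovalent palladium, decarboxylation of the formate, reductive elimination) replaces the triflate by hydrogen at C7 without moving the C7=C8 bond or touching C9.

Step 13
Reactants: 23 bis-silyl ether
Product: 24 (13S)-labd-7-ene-3β,15-diol
Conditions: Bu4NF, THF, 60 °C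
Reagents that add atoms: none
Why: Fluoride-driven desilylation; warming is needed for the hindered 3β-silyl ether, and the medium cannot move the isolated C7=C8 bond.

Step 14
Reactants: 24 diol
Product: 25 (13S)-labd-7-ene-3β,15-diyl diformate (CNP0137609.1)
Conditions: HCO2H + Ac2O (premixed, 55 °C, then cooled), pyridine, CH2Cl2, 0 °C to rt
Reagents that add atoms: formic acid, O=CO (transferred as acetic formic anhydride, CC(=O)OC=O)
Why: O-Formylation by a mixed anhydride: alcohols attack the more electrophilic formyl carbonyl of acetic formic anhydride, so both the primary C15 and the hindered equatorial C3 alcohol become formates under non-acidic conditions that leave the trisubstituted alkene and all five stereocentres untouched.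

Compound list
1 | (R)-carvone | CC1=CC[C@@H](C(C)=C)CC1=O | starting material
2 | iodomethane | CI | starting material
3 | lithium dienolate of carvone | CC1=CC[C@@H](C(C)=C)C=C1[O-].[Li+] | intermediate
4 | 6-methylcarvone (C10 epimers) | CC1=CC[C@@H](C(C)=C)C(C)C1=O | intermediate
5 | propargyl bromide | C#CCBr | starting material
6 | lithium enolate of 6-methylcarvone | CC1=CC[C@@H](C(C)=C)C(C)=C1[O-].[Li+] | intermediate
7 | (5S,6S)-6-methyl-6-propargylcarvone | CC1=CC[C@@H](C(C)=C)[C@](C)(CC#C)C1=O | intermediate
8 | (E)-alkenyl(dicyclohexyl)borane from 7 | CC1=CC[C@@H](C(C)=C)[C@](C)(C/C=C/B(C2CCCCC2)C2CCCCC2)C1=O | intermediate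
9 | 6-methyl-6-(3-oxopropyl)carvone, chain trans to isopropenyl | CC1=CC[C@@H](C(C)=C)[C@](C)(CCC=O)C1=O | intermediate
10 | 3β-hydroxy-4,4,8,10-tetramethyl-trans-octal-7-en-9-one | CC1=CC[C@H]2C(C)(C)[C@@H](O)CC[C@]2(C)C1=O | intermediate
11 | 3β-TBS ether of 10 | CC1=CC[C@H]2C(C)(C)[C@@H](O[Si](C)(C)C(C)(C)C)CC[C@]2(C)C1=O | intermediate
12 | (S)-citronellol | CC(C)=CCC[C@H](C)CCO | starting material
13 | (S)-citronellyl TBS ether | CC(C)=CCC[C@H](C)CCO[Si](C)(C)C(C)(C)C | intermediate
14 | (S)-6-(TBS-oxy)-4-methylhexanal | O=CCC[C@H](C)CCO[Si](C)(C)C(C)(C)C | intermediate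
15 | (S)-6-(TBS-oxy)-4-methylhexanoic acid | OC(=O)CC[C@H](C)CCO[Si](C)(C)C(C)(C)C | intermediate
16 | acyl hypoiodite of 15 | IOC(=O)CC[C@H](C)CCO[Si](C)(C)C(C)(C)C | intermediate
17 | (R)-5-iodo-3-methylpentyl TBS ether | ICC[C@H](C)CCO[Si](C)(C)C(C)(C)C | intermediate
18 | alkyllithium from 17 | [Li]CC[C@H](C)CCO[Si](C)(C)C(C)(C)C | intermediate
19 | (13S)-3β,15-bis(TBS-oxy)labd-7-en-9β-ol | CC1=CC[C@H]2C(C)(C)[C@@H](O[Si](C)(C)C(C)(C)C)CC[C@]2(C)[C@]1(O)CC[C@H](C)CCO[Si](C)(C)C(C)(C)C | intermediate
20 | (13S)-3β,15-bis(TBS-oxy)labd-8-en-7-one | CC=1C(=O)C[C@H]2C(C)(C)[C@@H](O[Si](C)(C)C(C)(C)C)CC[C@]2(C)C=1CC[C@H](C)CCO[Si](C)(C)C(C)(C)C | intermediate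
21 | C7–C8 lithium enolate, 9α-H | CC1=C([O-])C[C@H]2C(C)(C)[C@@H](O[Si](C)(C)C(C)(C)C)CC[C@]2(C)[C@H]1CC[C@H](C)CCO[Si](C)(C)C(C)(C)C.[Li+] | intermediate
22 | (13S)-3β,15-bis(TBS-oxy)labd-7-en-7-yl triflate | CC1=C(OS(=O)(=O)C(F)(F)F)C[C@H]2C(C)(C)[C@@H](O[Si](C)(C)C(C)(C)C)CC[C@]2(C)[C@H]1CC[C@H](C)CCO[Si](C)(C)C(C)(C)C | intermediate
23 | (13S)-3β,15-bis(TBS-oxy)labd-7-ene | CC1=CC[C@H]2C(C)(C)[C@@H](O[Si](C)(C)C(C)(C)C)CC[C@]2(C)[C@H]1CC[C@H](C)CCO[Si](C)(C)C(C)(C)C | intermediate
24 | (13S)-labd-7-ene-3β,15-diol | CC1=CC[C@H]2C(C)(C)[C@@H](O)CC[C@]2(C)[C@H]1CC[C@H](C)CCO | intermediate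
25 | (13S)-labd-7-ene-3β,15-diyl diformate | CC1=CC[C@H]2C(C)(C)[C@@H](OC=O)CC[C@]2(C)[C@H]1CC[C@H](C)CCOC=O | target

Total step count: 14. Longest linear sequence: 11 steps (steps 1–5 and 9–14). Steps 6–8 form the convergent side-chain branch.

Steps most likely to fail

Step 4. β-Scission of the alkoxy radical back to the open C4 radical may outrun its reduction. The substrate would then drain into plain hydrogenation of the isopropenyl group, or the aldehyde would be consumed by the silane.
Fallback: it sets out from 9 and makes the same C4 radical from a carbon–halogen bond in a tin hydride chain, where the alkoxy radical is quenched by very fast hydrogen transfer from Sn–H.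
- Markovnikov hydrobromination of the isopropenyl group (HBr/AcOH, 0 °C, the classical carvone hydrobromide reaction) should give the C4 tertiary bromide F1.
- Bu3SnH with Et3B/air in toluene at rt should then effect the 6-exo radical cyclisation of the bromo aldehyde.
- The route is rejoined at 10.

Step 9. Steric shielding of the C9 carbonyl between the quaternary C10 and the C8 methyl group may divert the alkyllithium into γ-deprotonation at C6, which only returns the enone.
Fallback: it sets out from 11 and 17 and turns this deprotonation to use.
- KN(SiMe3)2 then PhNTf2 converts 11 into the 6,8-dien-9-yl triflate F2.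
- Zn dust/LiCl in THF converts 17 into the alkylzinc iodide F3.
- Negishi coupling with PdCl2(dppf) joins them to the labda-6,8-diene F4.
- 1,4-Hydrogenation of the s-cis diene with (C10H8)Cr(CO)3 under H2 in THF follows. The Cr(CO)3 fragment binds the α face away from the 10β-methyl group and delivers hydrogen to C6 and C9 on that face.
- The route is rejoined at 23, which bypasses steps 10–12.

Step 11. Slow O-sulfonylation of the hindered tetrasubstituted enolate may allow proton exchange. That would scramble the enolate regiochemistry or simply return the saturated ketone.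
Fallback: it sets out from 20 and sets C9 by allylic hydrogenolysis instead.
- Luche reduction (NaBH4, CeCl3·7H2O, MeOH, −20 °C; axial hydride delivery from the α face) should give the 7β-allylic alcohol F5.
- Acetic formic anhydride/pyridine gives the allylic formate F6.
- Tsuji-type decarboxylative hydrogenolysis with Pd(OAc)2/PBu3 in dioxane follows. Zerovalent palladium ionises anti to the formate, so it sits on the α face, and hydride passes from palladium to the more substituted allyl terminus C9 on that face.
- This gives the C7=C8 alkene with 9α-H, and the route is rejoined at 23.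

Further compounds
F1 | step 4 | C4 tertiary bromide of 9 (hydrobromide of 6-methyl-6-(3-oxopropyl)carvone) | CC1=CC[C@@H](C(C)(C)Br)[C@](C)(CCC=O)C1=O
F2 | step 9 | 3β-(TBS-oxy)-4,4,8,10-tetramethyl-trans-octala-6,8-dien-9-yl triflate | CC=1C=C[C@H]2C(C)(C)[C@@H](O[Si](C)(C)C(C)(C)C)CC[C@]2(C)C=1OS(=O)(=O)C(F)(F)F
F3 | step 9 | 5-(TBS-oxy)-3-methylpentylzinc iodide | I[Zn]CC[C@H](C)CCO[Si](C)(C)C(C)(C)C
F4 | step 9 | (13S)-3β,15-bis(TBS-oxy)labda-6,8-diene | CC=1C=C[C@H]2C(C)(C)[C@@H](O[Si](C)(C)C(C)(C)C)CC[C@]2(C)C=1CC[C@H](C)CCO[Si](C)(C)C(C)(C)C
F5 | step 11 | (13S)-3β,15-bis(TBS-oxy)labd-8-en-7β-ol | CC=1[C@@H](O)C[C@H]2C(C)(C)[C@@H](O[Si](C)(C)C(C)(C)C)CC[C@]2(C)C=1CC[C@H](C)CCO[Si](C)(C)C(C)(C)C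
F6 | step 11 | (13S)-3β,15-bis(TBS-oxy)labd-8-en-7β-yl formate | CC=1[C@@H](OC=O)C[C@H]2C(C)(C)[C@@H](O[Si](C)(C)C(C)(C)C)CC[C@]2(C)C=1CC[C@H](C)CCO[Si](C)(C)C(C)(C)C
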